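**Retrosynthetic overview**
1. The C8 senecioate and C13 acetate go on last. The ten-membered ring is closed at C2–C3 by ring-closing metathesis of two vinyl oxiranes, then diimide reduction. Ring order: oxiranes, then butenolide, then carbocycle.
2. Butenolide: the C6–C7 bond comes from Ni/Cr coupling of the west (Z)-enol triflate 25 with the east cis-epoxy aldehyde 29, and the lactone closes in the same flask.
3. Key C–C bond C7–C11: intermolecular lithium-enolate aldol joining west aldehyde 17 to propanoate 20 (C11–C13), followed by oxidation and triflation.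
4. West fragment: C8–C9 by catalytic asymmetric carbonyl methallylation of aldehyde 4. The Z-alkene is locked by RCM to a dihydropyranone, and the C1/C10 oxirane is set by Sharpless epoxidation.
5. East fragment: Sharpless epoxidation of (Z)-3-methylpent-2-en-4-yn-1-ol sets C4/C5, then semi-hydrogenation and oxidation.

Assumption: the SMILES is taken literally, i.e. (1S,4S,5R,6R,8R,10R) in germacrane numbering with both oxiranes cis-fused to the ring; germacrane numbering is used for atom labels (C1–C10 ring, C11–C13 lactone carbons, C14 on C10, C15 on C4); PMB = 4-methoxybenzyl, TBS = tert-butyldimethylsilyl.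

**Step 1**
Reactants: 1 (Z)-but-2-ene-1,4-diol
Product: 2 (Z)-1,4-bis(PMB-oxy)but-2-ene
Conditions: NaH, PMBCl, Bu4NI (cat.), THF/DMF, 0 °C to rt
Reagents that add atoms: 4-methoxybenzyl chloride, COc1ccc(CCl)cc1
Why: Williamson etherification of both primary alkoxides; no stereocentre is involved.

**Step 2**
Reactants: 2 (Z)-1,4-bis(PMB-oxy)but-2-ene
Product: 4 2-(PMB-oxy)acetaldehyde, via secondary ozonide 3 (not isolated)
Conditions: O3, CH2Cl2, −78 °C; then Me2S, −78 °C to rt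
Reagents that add atoms: ozone, [O-][O+]=O
Why: Ozonolysis with reductive work-up cleaves the symmetric alkene into two molecules of the aldehyde.

**Step 3**
Reactants: 4 2-(PMB-oxy)acetaldehyde; 5 tributyl(2-methylallyl)stannane
Product: 6 (2R)-1-(PMB-oxy)-4-methylpent-4-en-2-ol
Conditions: (R)-BINOL (10 mol%), Ti(OiPr)4 (10 mol%), 4 Å MS, CH2Cl2, −20 °C, 60 h; aq. NaHCO3
Reagents that add atoms: none
Why: Keck catalytic asymmetric carbonyl methallylation forms C8–C9, and the (R)-BINOL–Ti catalyst directs the methallyl group to the Re face to set C8 (R).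

**Step 4**
Reactants: 6 (2R)-1-(PMB-oxy)-4-methylpent-4-en-2-ol; 7 acryloyl chloride
Product: 8 (2R)-1-(PMB-oxy)-4-methylpent-4-en-2-yl acrylate
Conditions: Et3N, DMAP (cat.), CH2Cl2, 0 °C
Reagents that add atoms: none
Why: DMAP-assisted O-acylation of the secondary alcohol by the acid chloride, with no change at C8.

**Step 5**
Reactants: 8 (2R)-1-(PMB-oxy)-4-methylpent-4-en-2-yl acrylate
Product: 9 (6R)-4-methyl-6-(PMB-oxymethyl)-5,6-dihydro-2H-pyran-2-one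
Conditions: Grubbs II (3 mol%), CH2Cl2 (0.01 M), 40 °C
Reagents that add atoms: none
Why: Ring-closing metathesis of the acrylate with the 1,1-disubstituted alkene gives the six-membered lactone, which fixes the C1=C10 alkene as Z.

**Step 6**
Reactants: 9 (6R)-4-methyl-6-(PMB-oxymethyl)-5,6-dihydro-2H-pyran-2-one
Product: 10 (2Z,5R)-3-methyl-6-(PMB-oxy)hex-2-ene-1,5-diol
Conditions: DIBAL-H (4 equiv), CH2Cl2, −78 to 0 °C; Rochelle salt
Reagents that add atoms: none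
Why: Hydride reduction of the unsaturated lactone through the lactol gives the Z-allylic diol with the alkene geometry retained.

**Step 7**
Reactants: 10 (2Z,5R)-3-methyl-6-(PMB-oxy)hex-2-ene-1,5-diol
Product: 11 (2Z,5R)-3-methyl-6-(PMB-oxy)-1,5-bis(TBS-oxy)hex-2-ene
Conditions: TBSCl (2.5 equiv), imidazole, DMF, rt
Reagents that add atoms: tert-butyldimethylsilyl chloride, CC(C)(C)[Si](C)(C)Cl
Why: Imidazole-promoted silylation protects both hydroxyl groups.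

**Step 8**
Reactants: 11 (2Z,5R)-3-methyl-6-(PMB-oxy)-1,5-bis(TBS-oxy)hex-2-ene
Product: 12 (2Z,5R)-3-methyl-6-(PMB-oxy)-5-(TBS-oxy)hex-2-en-1-ol
Conditions: CSA (10 mol%), MeOH/CH2Cl2 1:1, −10 °C
Reagents that add atoms: none
Why: Acid-catalysed methanolysis removes the unhindered primary allylic silyl ether far faster than the secondary one, and the PMB ether is stable.

**Step 9**
Reactants: 12 (2Z,5R)-3-methyl-6-(PMB-oxy)-5-(TBS-oxy)hex-2-en-1-ol
Product: 13 [(2S,3R)-3-methyl-3-[(2R)-3-(PMB-oxy)-2-(TBS-oxy)propyl]oxiran-2-yl]methanol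
Conditions: Ti(OiPr)4 (20 mol%), L-(+)-DET (25 mol%), t-BuOOH, 4 Å MS, CH2Cl2, −20 °C
Reagents that add atoms: tert-butyl hydroperoxide, CC(C)(C)OO
Why: Sharpless asymmetric epoxidation of this nerol-type Z-allylic alcohol with L-(+)-tartrate sets C1 (S) and C10 (R) by reagent control, and the minor enantiomer from step 3 becomes a separable diastereomer.

**Step 10**
Reactants: 13 [(2S,3R)-3-methyl-3-[(2R)-3-(PMB-oxy)-2-(TBS-oxy)propyl]oxiran-2-yl]methanol
Product: 14 (2R,3R)-3-methyl-3-[(2R)-3-(PMB-oxy)-2-(TBS-oxy)propyl]oxirane-2-carbaldehyde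
Conditions: TEMPO (10 mol%), PhI(OAc)2, CH2Cl2, rt
Reagents that add atoms: none
Why: TEMPO/oxoammonium oxidation converts the primary alcohol into the aldehyde without base, so the oxirane centres are untouched (the descriptor at C1 changes only by CIP priority).

**Step 11**
Reactants: 14 (2R,3R)-3-methyl-3-[(2R)-3-(PMB-oxy)-2-(TBS-oxy)propyl]oxirane-2-carbaldehyde
Product: 15 (2R,3S)-3-ethenyl-2-methyl-2-[(2R)-3-(PMB-oxy)-2-(TBS-oxy)propyl]oxirane
Conditions: Ph3PCH3Br, KHMDS, THF, 0 °C; then 14, −78 to 0 °C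
Reagents that add atoms: methyltriphenylphosphonium bromide, C[P+](c1ccccc1)(c1ccccc1)c1ccccc1.[Br-]
Why: Wittig methylenation of the non-enolizable epoxy aldehyde gives the vinyl oxirane needed for the later metathesis.

**Step 12**
Reactants: 15 (2R,3S)-3-ethenyl-2-methyl-2-[(2R)-3-(PMB-oxy)-2-(TBS-oxy)propyl]oxirane
Product: 16 (2R)-3-[(2R,3S)-3-ethenyl-2-methyloxiran-2-yl]-2-(TBS-oxy)propan-1-ol
Conditions: DDQ, CH2Cl2/pH 7 buffer 10:1, 0 °C
Reagents that add atoms: none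
Why: Oxidative PMB cleavage with DDQ frees the C7 alcohol under neutral conditions that spare the silyl ether and the vinyl oxirane.

**Step 13**
Reactants: 16 (2R)-3-[(2R,3S)-3-ethenyl-2-methyloxiran-2-yl]-2-(TBS-oxy)propan-1-ol
Product: 17 (2R)-3-[(2R,3S)-3-ethenyl-2-methyloxiran-2-yl]-2-(TBS-oxy)propanal
Conditions: TEMPO (10 mol%), PhI(OAc)2, CH2Cl2, 0 °C to rt; used at once
Reagents that add atoms: none
Why: Non-basic TEMPO oxidation gives the α-silyloxy aldehyde without epimerizing C8.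

**Step 14**
Reactants: 18 methyl acrylate; 19 4-methoxybenzyl alcohol
Product: 20 methyl 3-(PMB-oxy)propanoate
Conditions: KOtBu (5 mol%), THF, 0 °C to rt
Reagents that add atoms: none
Why: Base-catalysed oxa-Michael addition of the alkoxide to the acrylate gives the C11–C13 unit.

**Step 15**
Reactants: 17 (2R)-3-[(2R,3S)-3-ethenyl-2-methyloxiran-2-yl]-2-(TBS-oxy)propanal; 20 methyl 3-(PMB-oxy)propanoate
Product: 22 methyl (4R)-5-[(2R,3S)-3-ethenyl-2-methyloxiran-2-yl]-3-hydroxy-2-(PMB-oxymethyl)-4-(TBS-oxy)pentanoate (C2/C3 mixture), via lithium ester enolate 21 (not isolated)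
Conditions: LDA, THF, −78 °C, 20; then 17, −78 °C, 1 h; AcOH quench at −78 °C
Reagents that add atoms: none
Why: Directed intermolecular aldol addition forms C7–C11 because the kinetic lithium enolate adds to the activated α-silyloxy aldehyde at −78 °C faster than it loses alkoxide; the two new centres are left uncontrolled since both become sp2 later.

**Step 16**
Reactants: 22 methyl (4R)-5-[(2R,3S)-3-ethenyl-2-methyloxiran-2-yl]-3-hydroxy-2-(PMB-oxymethyl)-4-(TBS-oxy)pentanoate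
Product: 23 methyl (4R)-5-[(2R,3S)-3-ethenyl-2-methyloxiran-2-yl]-3-oxo-2-(PMB-oxymethyl)-4-(TBS-oxy)pentanoate (C2 epimers)
Conditions: Dess–Martin periodinane, pyridine, CH2Cl2, 0 °C to rt
Reagents that add atoms: none
Why: Dess–Martin oxidation of the β-hydroxy ester gives the β-keto ester under buffered conditions that leave C8 and the oxirane intact.

**Step 17**
Reactants: 23 methyl (4R)-5-[(2R,3S)-3-ethenyl-2-methyloxiran-2-yl]-3-oxo-2-(PMB-oxymethyl)-4-(TBS-oxy)pentanoate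
Product: 25 methyl (2Z,4R)-5-[(2R,3S)-3-ethenyl-2-methyloxiran-2-yl]-2-(PMB-oxymethyl)-4-(TBS-oxy)-3-(triflyloxy)pent-2-enoate, via sodium enolate 24 (not isolated)
Conditions: NaH, toluene, 0 °C; then Tf2O, −78 to 0 °C
Reagents that add atoms: trifluoromethanesulfonic anhydride, O=S(=O)(OS(=O)(=O)C(F)(F)F)C(F)(F)F
Why: O-Triflation of the chelated sodium enolate gives the Z enol triflate with OTf cis to the ester, and only the acidic C11–H is removed so C8 is not epimerized.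

**Step 18**
Reactants: 26 (2Z)-3-methylpent-2-en-4-yn-1-ol
Product: 27 [(2R,3S)-3-ethynyl-3-methyloxiran-2-yl]methanol
Conditions: Ti(OiPr)4 (20 mol%), D-(−)-DET (25 mol%), t-BuOOH, 4 Å MS, CH2Cl2, −20 °C
Reagents that add atoms: tert-butyl hydroperoxide, CC(C)(C)OO
Why: Sharpless asymmetric epoxidation with D-(−)-tartrate sets C5 (R) and C4 (S) by reagent control; the alkyne is inert and the small cis ethynyl group keeps the Z-alcohol a good substrate.

**Step 19**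
Reactants: 27 [(2R,3S)-3-ethynyl-3-methyloxiran-2-yl]methanol
Product: 28 [(2R,3S)-3-ethenyl-3-methyloxiran-2-yl]methanol
Conditions: H2 (1 atm), Lindlar catalyst, quinoline, EtOAc, 0 °C to rt, stopped at 1 equiv
Reagents that add atoms: none
Why: Lindlar semi-hydrogenation stops the terminal alkyne at the alkene on poisoned palladium without hydrogenolysis of the oxirane.

**Step 20**
Reactants: 28 [(2R,3S)-3-ethenyl-3-methyloxiran-2-yl]methanol
Product: 29 (2S,3S)-3-ethenyl-3-methyloxirane-2-carbaldehyde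
Conditions: TEMPO (10 mol%), PhI(OAc)2, CH2Cl2, 0 °C to rt; volatile, used as a solution
Reagents that add atoms: none
Why: TEMPO oxidation gives the cis-epoxy aldehyde without base, so C4 and C5 are unchanged (the descriptor at C5 changes only by CIP priority).

**Step 21**
Reactants: 25 methyl (2Z,4R)-5-[(2R,3S)-3-ethenyl-2-methyloxiran-2-yl]-2-(PMB-oxymethyl)-4-(TBS-oxy)-3-(triflyloxy)pent-2-enoate; 29 (2S,3S)-3-ethenyl-3-methyloxirane-2-carbaldehyde
Product: 31 (5R)-5-[(2R,3S)-3-ethenyl-3-methyloxiran-2-yl]-4-{(1R)-2-[(2R,3S)-3-ethenyl-2-methyloxiran-2-yl]-1-(TBS-oxy)ethyl}-3-(PMB-oxymethyl)furan-2(5H)-one, via open hydroxy ester 30 (not isolated)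
Conditions: CrCl2 (5 equiv), NiCl2 (2 mol%), DMF/THF, rt, 29 (2 equiv); aq. serinate work-up, PPTS (cat.) if lactonization is incomplete
Reagents that add atoms: none
Why: Nozaki–Hiyama–Kishi coupling forms C6–C7: the alkenylchromium adds to the cis-epoxy aldehyde anti to the oxirane C–O bond (Felkin–Anh), giving the erythro 6R carbinol, and the chromium alkoxide closes the butenolide on the cis ester.

**Step 22**
Reactants: 31 (5R)-5-[(2R,3S)-3-ethenyl-3-methyloxiran-2-yl]-4-{(1R)-2-[(2R,3S)-3-ethenyl-2-methyloxiran-2-yl]-1-(TBS-oxy)ethyl}-3-(PMB-oxymethyl)furan-2(5H)-one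
Product: 32 (5R)-5-[(2R,3S)-3-ethenyl-3-methyloxiran-2-yl]-4-{(1R)-2-[(2R,3S)-3-ethenyl-2-methyloxiran-2-yl]-1-(TBS-oxy)ethyl}-3-(hydroxymethyl)furan-2(5H)-one
Conditions: DDQ, CH2Cl2/pH 7 buffer 10:1, 0 °C
Reagents that add atoms: none
Why: Oxidative PMB cleavage frees the C13 alcohol under neutral conditions compatible with both vinyl oxiranes and the butenolide.

**Step 23**
Reactants: 32 (5R)-5-[(2R,3S)-3-ethenyl-3-methyloxiran-2-yl]-4-{(1R)-2-[(2R,3S)-3-ethenyl-2-methyloxiran-2-yl]-1-(TBS-oxy)ethyl}-3-(hydroxymethyl)furan-2(5H)-one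
Product: 33 (5R)-3-(acetoxymethyl)-5-[(2R,3S)-3-ethenyl-3-methyloxiran-2-yl]-4-{(1R)-2-[(2R,3S)-3-ethenyl-2-methyloxiran-2-yl]-1-(TBS-oxy)ethyl}furan-2(5H)-one
Conditions: Ac2O, pyridine, DMAP (cat.), CH2Cl2, 0 °C
Reagents that add atoms: acetic anhydride, CC(=O)OC(C)=O
Why: Acetylation of the primary allylic alcohol installs the C13 acetate before the sensitive macrocycle is formed.

**Step 24**
Reactants: 33 (5R)-3-(acetoxymethyl)-5-[(2R,3S)-3-ethenyl-3-methyloxiran-2-yl]-4-{(1R)-2-[(2R,3S)-3-ethenyl-2-methyloxiran-2-yl]-1-(TBS-oxy)ethyl}furan-2(5H)-one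
Product: 34 (1S,2Z,4S,5R,6R,8R,10R)-13-acetoxy-1,10:4,5-diepoxy-8-(TBS-oxy)germacra-2,7(11)-dien-12,6-olide
Conditions: Hoveyda–Grubbs II (10 mol%), 1,4-benzoquinone (20 mol%), toluene (1 mM), 60–80 °C
Reagents that add atoms: none
Why: Ring-closing metathesis of the two vinyl oxiranes closes the ten-membered ring at C2=C3; the arms sit on adjacent butenolide carbons and both oxiranes are cis, no stereocentre is touched, and any E isomer converges in step 25.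

**Step 25**
Reactants: 34 (1S,2Z,4S,5R,6R,8R,10R)-13-acetoxy-1,10:4,5-diepoxy-8-(TBS-oxy)germacra-2,7(11)-dien-12,6-olide
Product: 35 (1S,4S,5R,6R,8R,10R)-13-acetoxy-1,10:4,5-diepoxy-8-(TBS-oxy)germacr-7(11)-en-12,6-olide
Conditions: 2-nitrobenzenesulfonohydrazide (8 equiv), Et3N, CH2Cl2, rt
Reagents that add atoms: none
Why: Diimide reduction saturates only the disubstituted ring alkene, leaving the tetrasubstituted butenolide alkene, the allylic acetate and the allylic oxiranes (no hydrogenolysis).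

**Step 26**
Reactants: 35 (1S,4S,5R,6R,8R,10R)-13-acetoxy-1,10:4,5-diepoxy-8-(TBS-oxy)germacr-7(11)-en-12,6-olide
Product: 36 (1S,4S,5R,6R,8R,10R)-13-acetoxy-1,10:4,5-diepoxy-8-hydroxygermacr-7(11)-en-12,6-olide
Conditions: HF·pyridine, pyridine, THF, 0 °C to rt
Reagents that add atoms: none
Why: Buffered fluoride desilylation frees the C8 alcohol without acetate migration or oxirane opening.

**Step 27**
Reactants: 36 (1S,4S,5R,6R,8R,10R)-13-acetoxy-1,10:4,5-diepoxy-8-hydroxygermacr-7(11)-en-12,6-olide; 37 3-methylbut-2-enoyl chloride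
Product: 38 CNP0228323.1 (1S,4S,5R,6R,8R,10R)-13-acetoxy-1,10:4,5-diepoxy-8-(3-methylbut-2-enoyloxy)germacr-7(11)-en-12,6-olide
Conditions: pyridine, DMAP (20 mol%), CH2Cl2, 0 °C to rt
Reagents that add atoms: none
Why: DMAP-catalysed acylation of the C8 alcohol with retention at C8; pyridine as the only base avoids vinylketene formation and deconjugation of the senecioyl group.

**Compound list**
1 | (Z)-but-2-ene-1,4-diol | OC/C=C\CO | starting material
2 | (Z)-1,4-bis(PMB-oxy)but-2-ene | COc1ccc(COC/C=C\COCc2ccc(OC)cc2)cc1 | intermediate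
3 | 3,5-bis(PMB-oxymethyl)-1,2,4-trioxolane (secondary ozonide; not isolated) | COc1ccc(COCC2OOC(COCc3ccc(OC)cc3)O2)cc1 | intermediate
4 | 2-(PMB-oxy)acetaldehyde | COc1ccc(COCC=O)cc1 | intermediate
5 | tributyl(2-methylallyl)stannane | C=C(C)C[Sn](CCCC)(CCCC)CCCC | starting material
6 | (2R)-1-(PMB-oxy)-4-methylpent-4-en-2-ol | C=C(C)C[C@H](COCc1ccc(OC)cc1)O | intermediate
7 | acryloyl chloride | C=CC(=O)Cl | starting material
8 | (2R)-1-(PMB-oxy)-4-methylpent-4-en-2-yl acrylate | C=C(C)C[C@H](COCc1ccc(OC)cc1)OC(=O)C=C | intermediate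
9 | (6R)-4-methyl-6-(PMB-oxymethyl)-5,6-dihydro-2H-pyran-2-one | O=C1C=C(C)C[C@H](COCc2ccc(OC)cc2)O1 | intermediate
10 | (2Z,5R)-3-methyl-6-(PMB-oxy)hex-2-ene-1,5-diol | OC/C=C(/C)C[C@H](COCc1ccc(OC)cc1)O | intermediate
11 | (2Z,5R)-3-methyl-6-(PMB-oxy)-1,5-bis(TBS-oxy)hex-2-ene | CC(C)(C)[Si](C)(C)OC/C=C(/C)C[C@H](COCc1ccc(OC)cc1)O[Si](C)(C)C(C)(C)C | intermediate
12 | (2Z,5R)-3-methyl-6-(PMB-oxy)-5-(TBS-oxy)hex-2-en-1-ol | OC/C=C(/C)C[C@H](COCc1ccc(OC)cc1)O[Si](C)(C)C(C)(C)C | intermediate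
13 | [(2S,3R)-3-methyl-3-[(2R)-3-(PMB-oxy)-2-(TBS-oxy)propyl]oxiran-2-yl]methanol | OC[C@@H]1O[C@]1(C)C[C@H](COCc2ccc(OC)cc2)O[Si](C)(C)C(C)(C)C | intermediate
14 | (2R,3R)-3-methyl-3-[(2R)-3-(PMB-oxy)-2-(TBS-oxy)propyl]oxirane-2-carbaldehyde | O=C[C@@H]1O[C@]1(C)C[C@H](COCc2ccc(OC)cc2)O[Si](C)(C)C(C)(C)C | intermediate
15 | (2R,3S)-3-ethenyl-2-methyl-2-[(2R)-3-(PMB-oxy)-2-(TBS-oxy)propyl]oxirane | C=C[C@@H]1O[C@]1(C)C[C@H](COCc2ccc(OC)cc2)O[Si](C)(C)C(C)(C)C | intermediate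
16 | (2R)-3-[(2R,3S)-3-ethenyl-2-methyloxiran-2-yl]-2-(TBS-oxy)propan-1-ol | C=C[C@@H]1O[C@]1(C)C[C@H](CO)O[Si](C)(C)C(C)(C)C | intermediate
17 | (2R)-3-[(2R,3S)-3-ethenyl-2-methyloxiran-2-yl]-2-(TBS-oxy)propanal | C=C[C@@H]1O[C@]1(C)C[C@H](C=O)O[Si](C)(C)C(C)(C)C | intermediate
18 | methyl acrylate | C=CC(=O)OC | starting material
19 | 4-methoxybenzyl alcohol | COc1ccc(CO)cc1 | starting material
20 | methyl 3-(PMB-oxy)propanoate | COC(=O)CCOCc1ccc(OC)cc1 | intermediate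
21 | lithium enolate of methyl 3-(PMB-oxy)propanoate (not isolated) | [Li+].COC([O-])=CCOCc1ccc(OC)cc1 | intermediate
22 | methyl (4R)-5-[(2R,3S)-3-ethenyl-2-methyloxiran-2-yl]-3-hydroxy-2-(PMB-oxymethyl)-4-(TBS-oxy)pentanoate (C2/C3 mixture) | C=C[C@@H]1O[C@]1(C)C[C@H](C(O)C(COCc2ccc(OC)cc2)C(=O)OC)O[Si](C)(C)C(C)(C)C | intermediate
23 | methyl (4R)-5-[(2R,3S)-3-ethenyl-2-methyloxiran-2-yl]-3-oxo-2-(PMB-oxymethyl)-4-(TBS-oxy)pentanoate (C2 epimers) | C=C[C@@H]1O[C@]1(C)C[C@H](C(=O)C(COCc2ccc(OC)cc2)C(=O)OC)O[Si](C)(C)C(C)(C)C | intermediate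
24 | sodium enolate of 23 (not isolated) | [Na+].COC(=O)C(COCc1ccc(OC)cc1)=C([O-])[C@@H](C[C@@]1(C)O[C@H]1C=C)O[Si](C)(C)C(C)(C)C | intermediate
25 | methyl (2Z,4R)-5-[(2R,3S)-3-ethenyl-2-methyloxiran-2-yl]-2-(PMB-oxymethyl)-4-(TBS-oxy)-3-(triflyloxy)pent-2-enoate | COC(=O)/C(COCc1ccc(OC)cc1)=C(\OS(=O)(=O)C(F)(F)F)[C@@H](C[C@@]1(C)O[C@H]1C=C)O[Si](C)(C)C(C)(C)C | intermediate
26 | (2Z)-3-methylpent-2-en-4-yn-1-ol | C#C/C(C)=C\CO | starting material
27 | [(2R,3S)-3-ethynyl-3-methyloxiran-2-yl]methanol | OC[C@H]1O[C@@]1(C)C#C | intermediate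
28 | [(2R,3S)-3-ethenyl-3-methyloxiran-2-yl]methanol | OC[C@H]1O[C@@]1(C)C=C | intermediate
29 | (2S,3S)-3-ethenyl-3-methyloxirane-2-carbaldehyde | O=C[C@H]1O[C@@]1(C)C=C | intermediate
30 | methyl (4R)-5-[(2R,3S)-3-ethenyl-2-methyloxiran-2-yl]-3-{(R)-[(2R,3S)-3-ethenyl-3-methyloxiran-2-yl](hydroxy)methyl}-2-(PMB-oxymethyl)-4-(TBS-oxy)pent-2-enoate (ester cis to the new carbinol; Cr(III) alkoxide; not isolated) | COC(=O)/C(COCc1ccc(OC)cc1)=C(\[C@@H](O)[C@H]1O[C@@]1(C)C=C)[C@@H](C[C@@]1(C)O[C@H]1C=C)O[Si](C)(C)C(C)(C)C | intermediate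
31 | (5R)-5-[(2R,3S)-3-ethenyl-3-methyloxiran-2-yl]-4-{(1R)-2-[(2R,3S)-3-ethenyl-2-methyloxiran-2-yl]-1-(TBS-oxy)ethyl}-3-(PMB-oxymethyl)furan-2(5H)-one | COc1ccc(COCC2=C([C@@H](C[C@@]3(C)O[C@H]3C=C)O[Si](C)(C)C(C)(C)C)[C@@H](OC2=O)[C@H]2O[C@@]2(C)C=C)cc1 | intermediate
32 | (5R)-5-[(2R,3S)-3-ethenyl-3-methyloxiran-2-yl]-4-{(1R)-2-[(2R,3S)-3-ethenyl-2-methyloxiran-2-yl]-1-(TBS-oxy)ethyl}-3-(hydroxymethyl)furan-2(5H)-one | OCC1=C([C@@H](C[C@@]2(C)O[C@H]2C=C)O[Si](C)(C)C(C)(C)C)[C@@H](OC1=O)[C@H]1O[C@@]1(C)C=C | intermediate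
33 | (5R)-3-(acetoxymethyl)-5-[(2R,3S)-3-ethenyl-3-methyloxiran-2-yl]-4-{(1R)-2-[(2R,3S)-3-ethenyl-2-methyloxiran-2-yl]-1-(TBS-oxy)ethyl}furan-2(5H)-one | CC(=O)OCC1=C([C@@H](C[C@@]2(C)O[C@H]2C=C)O[Si](C)(C)C(C)(C)C)[C@@H](OC1=O)[C@H]1O[C@@]1(C)C=C | intermediate
34 | (1S,2Z,4S,5R,6R,8R,10R)-13-acetoxy-1,10:4,5-diepoxy-8-(TBS-oxy)germacra-2,7(11)-dien-12,6-olide | CC(=O)OCC1=C2[C@@H](OC1=O)[C@H]1O[C@@]1(C)/C=C\[C@@H]1O[C@]1(C)C[C@H]2O[Si](C)(C)C(C)(C)C | intermediate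
35 | (1S,4S,5R,6R,8R,10R)-13-acetoxy-1,10:4,5-diepoxy-8-(TBS-oxy)germacr-7(11)-en-12,6-olide | CC(=O)OCC1=C2[C@@H](OC1=O)[C@H]1O[C@@]1(C)CC[C@@H]1O[C@]1(C)C[C@H]2O[Si](C)(C)C(C)(C)C | intermediate
36 | (1S,4S,5R,6R,8R,10R)-13-acetoxy-1,10:4,5-diepoxy-8-hydroxygermacr-7(11)-en-12,6-olide | CC(=O)OCC1=C2[C@@H](OC1=O)[C@H]1O[C@@]1(C)CC[C@@H]1O[C@]1(C)C[C@H]2O | intermediate
37 | 3-methylbut-2-enoyl chloride | CC(C)=CC(=O)Cl | starting material
38 | CNP0228323.1, (1S,4S,5R,6R,8R,10R)-13-acetoxy-1,10:4,5-diepoxy-8-(3-methylbut-2-enoyloxy)germacr-7(11)-en-12,6-olide | CC(=O)OCC1=C2[C@@H](OC1=O)[C@H]1O[C@@]1(C)CC[C@@H]1O[C@]1(C)C[C@H]2OC(=O)C=C(C)C | target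

**Step count**
Total steps: 27. Longest linear sequence: 23 (steps 1–13, 15–17, 21–27); side branches are step 14 and steps 18–20.

**Three steps most likely to fail, with fallbacks**

Step 24 (metathesis closure of the strained ten-membered ring; risk of dimers or no closure). The fallback inverts the order of the two unions, sets out from 25 and 28, and comes back at 35. Cross-metathesis of 25 with excess 28 (Hoveyda–Grubbs II, CH2Cl2, 40 °C) joins C2=C3 first and gives the cross-metathesis alcohol F1. Diimide (2-nitrobenzenesulfonohydrazide, Et3N) gives the saturated alcohol F2. TEMPO/PhI(OAc)2 gives the epoxy aldehyde triflate F3. High-dilution CrCl2/NiCl2 (DMF, 2 mM) then closes the ring at C6–C7 with in-flask lactonization, giving the macrocyclic butenolide PMB ether F4. DDQ gives the C13 alcohol F5, and Ac2O/pyridine gives 35.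

Step 21 (Ni/Cr coupling of a hindered tetrasubstituted enol triflate; C6 selectivity rests on substrate control and the vinyl oxiranes must survive). The fallback sets C6 by reduction instead of addition, sets out from 23 (with 29), and comes back at 31. Triflation of 23 under non-chelating conditions (Tf2O, aq. Me4NOH, toluene) gives the trans enol triflate F6, with OTf trans to the ester. Its Ni/Cr coupling with 29 gives the non-lactonizing hydroxy ester F7 as a C6 mixture. Dess–Martin oxidation gives the epoxy ketone F8. Zn(BH4)2 in Et2O at −20 °C, under oxirane–carbonyl chelation, gives the erythro alcohol F9 with 6R configuration. Irradiation (350 nm, CH2Cl2) isomerizes the tetrasubstituted alkene, and the cis isomer lactonizes to 31.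

Step 19 (semi-hydrogenation of the ethynyl oxirane; over-reduction or C–O hydrogenolysis on a small volatile compound). The fallback reduces before epoxidizing, sets out from 26, and comes back at 28. Zn(Cu/Ag) in MeOH/H2O reduces the enyne 26 to the dienol F10, and Sharpless epoxidation of its allylic alkene with D-(−)-DET gives 28 directly.

**Further compounds**
F1 | step 24 | methyl (2Z,4R)-5-[(2R,3S)-3-{2-[(2S,3R)-3-(hydroxymethyl)-2-methyloxiran-2-yl]ethenyl}-2-methyloxiran-2-yl]-2-(PMB-oxymethyl)-4-(TBS-oxy)-3-(triflyloxy)pent-2-enoate | COC(=O)/C(COCc1ccc(OC)cc1)=C(\OS(=O)(=O)C(F)(F)F)[C@@H](C[C@@]1(C)O[C@H]1C=C[C@]1(C)O[C@@H]1CO)O[Si](C)(C)C(C)(C)C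
F2 | step 24 | methyl (2Z,4R)-5-[(2R,3S)-3-{2-[(2S,3R)-3-(hydroxymethyl)-2-methyloxiran-2-yl]ethyl}-2-methyloxiran-2-yl]-2-(PMB-oxymethyl)-4-(TBS-oxy)-3-(triflyloxy)pent-2-enoate | COC(=O)/C(COCc1ccc(OC)cc1)=C(\OS(=O)(=O)C(F)(F)F)[C@@H](C[C@@]1(C)O[C@H]1CC[C@]1(C)O[C@@H]1CO)O[Si](C)(C)C(C)(C)C
F3 | step 24 | methyl (2Z,4R)-5-[(2R,3S)-3-{2-[(2S,3S)-3-formyl-2-methyloxiran-2-yl]ethyl}-2-methyloxiran-2-yl]-2-(PMB-oxymethyl)-4-(TBS-oxy)-3-(triflyloxy)pent-2-enoate | COC(=O)/C(COCc1ccc(OC)cc1)=C(\OS(=O)(=O)C(F)(F)F)[C@@H](C[C@@]1(C)O[C@H]1CC[C@]1(C)O[C@@H]1C=O)O[Si](C)(C)C(C)(C)C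
F4 | step 24 | (1S,4S,5R,6R,8R,10R)-1,10:4,5-diepoxy-13-(PMB-oxy)-8-(TBS-oxy)germacr-7(11)-en-12,6-olide | COc1ccc(COCC2=C3[C@@H](OC2=O)[C@H]2O[C@@]2(C)CC[C@@H]2O[C@]2(C)C[C@H]3O[Si](C)(C)C(C)(C)C)cc1
F5 | step 24 | (1S,4S,5R,6R,8R,10R)-1,10:4,5-diepoxy-13-hydroxy-8-(TBS-oxy)germacr-7(11)-en-12,6-olide | OCC1=C2[C@@H](OC1=O)[C@H]1O[C@@]1(C)CC[C@@H]1O[C@]1(C)C[C@H]2O[Si](C)(C)C(C)(C)C
F6 | step 21 | methyl (2E,4R)-5-[(2R,3S)-3-ethenyl-2-methyloxiran-2-yl]-2-(PMB-oxymethyl)-4-(TBS-oxy)-3-(triflyloxy)pent-2-enoate (OTf trans to the ester) | COC(=O)/C(COCc1ccc(OC)cc1)=C(/OS(=O)(=O)C(F)(F)F)[C@@H](C[C@@]1(C)O[C@H]1C=C)O[Si](C)(C)C(C)(C)C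
F7 | step 21 | methyl (4R)-5-[(2R,3S)-3-ethenyl-2-methyloxiran-2-yl]-3-{[(2R,3S)-3-ethenyl-3-methyloxiran-2-yl](hydroxy)methyl}-2-(PMB-oxymethyl)-4-(TBS-oxy)pent-2-enoate (ester trans to the carbinol; C6 mixture) | COC(=O)/C(COCc1ccc(OC)cc1)=C(/C(O)[C@H]1O[C@@]1(C)C=C)[C@@H](C[C@@]1(C)O[C@H]1C=C)O[Si](C)(C)C(C)(C)C
F8 | step 21 | methyl (4R)-5-[(2R,3S)-3-ethenyl-2-methyloxiran-2-yl]-3-{[(2S,3S)-3-ethenyl-3-methyloxiran-2-yl]carbonyl}-2-(PMB-oxymethyl)-4-(TBS-oxy)pent-2-enoate (ester trans to the ketone) | COC(=O)/C(COCc1ccc(OC)cc1)=C(/C(=O)[C@H]1O[C@@]1(C)C=C)[C@@H](C[C@@]1(C)O[C@H]1C=C)O[Si](C)(C)C(C)(C)C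
F9 | step 21 | methyl (4R)-5-[(2R,3S)-3-ethenyl-2-methyloxiran-2-yl]-3-{(R)-[(2R,3S)-3-ethenyl-3-methyloxiran-2-yl](hydroxy)methyl}-2-(PMB-oxymethyl)-4-(TBS-oxy)pent-2-enoate (ester trans to the carbinol) | COC(=O)/C(COCc1ccc(OC)cc1)=C(/[C@@H](O)[C@H]1O[C@@]1(C)C=C)[C@@H](C[C@@]1(C)O[C@H]1C=C)O[Si](C)(C)C(C)(C)C
F10 | step 19 | (2Z)-3-methylpenta-2,4-dien-1-ol | C=C/C(C)=C\CO
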